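The target, 8α-vanilloyloxyguai-1(10)-ene-4β,6β-diol, is disconnected at C4–C5. The key step exploits the position of C5 in ring B. C5 lies between C6=C7 and C1=C10, is the vinylogous α-position of a C8 ketone, and is the direct neighbour of C4, the carbinol carbon of ring A. An achiral 2-isopropyl-6-methyl-5-(3-oxobutyl)cyclohepta-2,5-dienone is therefore closed with a chiral primary amine. Its trienamine attacks the tethered methyl ketone through C5 and creates ring A, the C4–C5 bond and both ring A stereocentres in one catalytic operation. C6, C7 and C8 are then relayed from these centres.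

Key step: step 7

Numbering: guaiane numbering (ring A = C1–C5; ring B = C1, C5–C10) is used for the ring atoms from compound 5 onward. The target has 4β-OH, 5α-H, 6β-OH, 7α-H (isopropyl β) and 8α-acyloxy, which is (4S,5S,6R,7S,8S).

Of the pseudo-enantiomeric quinidine- and quinine-derived 9-epi-amines, the one that favours (4S,5R)-11 is chosen by trial.

Design notes
- Loss of H-5 from the C8 iminium ion gives a linearly conjugated trienamine, a 1-aminocyclohepta-1,3,5-triene. The cross-conjugated isomer formed by loss of H-9 is in equilibrium with it but cannot cyclise.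
- The ring carbonyl is kept as a dimethyl ketal from the moment the seven-membered ring exists. A free 2-bromocyclohepta-2,5-dienone is enolisable and would lose HBr to a tropone.
- C1=C10 is the most electron-rich alkene, so oxygen is brought to C6=C7 only under the direction of an allylic 8β-OH.
- The C7–O bond is then cleaved by electron transfer through a C8 ketone, which avoids hydride substitution at a fully substituted carbon.
- C8 is finally set by hydride delivery from 6β-OH.
- Ring A holds C4 pseudo-equatorial on C5. In the chair-like ring B, β is therefore axial at C6 and C8, and α is axial at C7.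

Step 1
Reactants: 1 4-bromo-3-methylanisole; 2 but-3-en-2-ol
Product: 3 4-(4-methoxy-2-methylphenyl)butan-2-one
Conditions: Pd(OAc)2 (2 mol%), P(o-tol)3, NaHCO3, DMF, 110 °C
Reagents that add atoms: none
Why: Heck reaction of an allylic alcohol, in which aryl–Pd adds to the terminal alkene carbon and β-hydride elimination toward the carbinol carbon followed by tautomerisation gives the saturated methyl ketone directly, so no separate hydrogenation is needed.

Step 2
Reactants: 3 4-(4-methoxy-2-methylphenyl)butan-2-one
Product: 4 4-(3,3-dimethoxybutyl)-3-methylanisole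
Conditions: HC(OMe)3, MeOH, TsOH (cat.), rt
Reagents that add atoms: trimethyl orthoformate, COC(OC)OC; methanol, CO
Why: Acid-catalysed ketalisation driven by the orthoester masks the ketone against dissolving metal and strong base, and the acyclic ketal is chosen because it later falls off under acid mild enough to leave a β,γ-unsaturated ketone in place.

Step 3
Reactants: 4 4-(3,3-dimethoxybutyl)-3-methylanisole
Product: 5 4-(3,3-dimethoxybutyl)-1-methoxy-5-methylcyclohexa-1,4-diene
Conditions: Li, liq. NH3, t-BuOH, THF, −78 to −33 °C
Reagents that add atoms: none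
Why: Birch reduction, in which protonation occurs at the two unsubstituted, mutually para positions ortho and meta to the methoxy group, so the 1,4-diene carries the enol ether (future C8=C6) and the tetrasubstituted alkene (future C1=C10) exactly where they are needed.

Step 4
Reactants: 5 4-(3,3-dimethoxybutyl)-1-methoxy-5-methylcyclohexa-1,4-diene
Product: 7 2-bromo-5-(3,3-dimethoxybutyl)-6-methylcyclohepta-2,5-dien-1-one dimethyl ketal, via dibromocyclopropane 6 (not isolated)
Conditions: CHBr3 (0.95 equiv), KOt-Bu, pentane, −20 °C; filter, concentrate cold; then NaHCO3, MeOH, 40 °C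
Reagents that add atoms: bromoform, BrC(Br)Br; methanol, CO
Why: Dibromocarbene cyclopropanation of the enol ether (the π bond with the highest HOMO and the only one with an unhindered CH terminus) followed by gem-dihalocyclopropane ring expansion, in which methoxy-assisted loss of the endo bromide opens the C8–C6 bond disrotatorily and methanol traps the oxocarbenium ion, so that C7 is inserted as a vinyl bromide and the ring carbonyl appears as a non-enolisable ketal that cannot lose HBr.

Step 5
Reactants: 7 2-bromo-5-(3,3-dimethoxybutyl)-6-methylcyclohepta-2,5-dien-1-one dimethyl ketal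
Product: 8 5-(3,3-dimethoxybutyl)-2-isopropyl-6-methylcyclohepta-2,5-dien-1-one dimethyl ketal
Conditions: i-PrMgCl, Pd(dppf)Cl2 (3 mol%), THF, 0 °C to rt
Reagents that add atoms: isopropylmagnesium chloride, CC(C)[Mg]Cl
Why: Kumada coupling of an alkenyl bromide with a secondary alkyl Grignard reagent, for which the wide bite angle of dppf makes reductive elimination faster than β-hydride elimination and so suppresses n-propyl and reduced products, while both ketals are inert.

Step 6
Reactants: 8 5-(3,3-dimethoxybutyl)-2-isopropyl-6-methylcyclohepta-2,5-dien-1-one dimethyl ketal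
Product: 9 2-isopropyl-6-methyl-5-(3-oxobutyl)cyclohepta-2,5-dien-1-one (achiral)
Conditions: 10% aq. oxalic acid on SiO2, CH2Cl2, rt
Reagents that add atoms: water, O
Why: Mild acid hydrolysis removes the allylic and the aliphatic dimethyl ketal in one operation, under the kind of conditions that release β,γ-unsaturated ketones from Birch products without moving C1=C10 into conjugation.

Step 7
Reactants: 9 2-isopropyl-6-methyl-5-(3-oxobutyl)cyclohepta-2,5-dien-1-one
Product: 11 (4S,5R)-4β-hydroxyguaia-1(10),6-dien-8-one (4-OH β; 4-CH3 α; H-5 α), via trienamine 10 (not isolated)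
Conditions: 9-amino(9-deoxy)-epi-quinidine or 9-amino(9-deoxy)-epi-quinine (20 mol%; pseudo-enantiomer chosen for the configuration of 11), 2-fluorobenzoic acid (40 mol%), toluene (0.02 M), 40 °C, argon
Reagents that add atoms: none
Why: Proposed new method: the primary amine condenses with the hindered C8 ketone and loss of the doubly allylic H-5 from the iminium ion gives the linear trienamine 10 (N–C8=C7–C6=C5–C1=C10), whose γ carbon C5 adds to the tethered C4 ketone before hydrolysis returns the C6=C7–C8 enone and the catalyst. The closest known reaction type is the amine-catalysed (dienamine) vinylogous aldol addition of cyclic enones to activated ketones, together with the classical intramolecular aldol cyclisation; a ring-forming version with an unactivated methyl ketone acceptor and an α-branched cycloheptadienone donor has not been shown. Ring A closes in a 5-(enolexo)-exo-trig mode, the nucleophilic C5=C6 bond lying outside the new ring. C5 is set by the catalyst, whose protonated quinuclidine hydrogen-bonds the acceptor carbonyl and presents it to one enantiotopic face of the flat trienamine, and C4 is set relative to C5 in the compact bicyclic transition state, where the methyl group takes the open sector next to H-5 (trans to C6) and the smaller oxygen the sector next to C6. The step needs site selectivity among the nucleophilic carbons and the tether secures it: C7 could only form a bridged seven-membered ring, C10 would need a 5-(enolendo) closure to a quaternary centre, C9 of the cross-conjugated isomer would need a trans-cyclohexene because C2 and C9 are trans on C1=C10, and enamines of the methyl ketone reach C6 only through an anti-Bredt bicycle. High dilution, exclusion of air and the absence of strong base hold back intermolecular aldol reactions, oxidation to a tropone, retro-aldol opening and loss of water.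

Step 8
Reactants: 11 (4S,5R)-4β-hydroxyguaia-1(10),6-dien-8-one
Product: 12 guaia-1(10),6-diene-4β,8β-diol (4S,5R,8R)
Conditions: (S)-2-methyl-CBS-oxazaborolidine (20 mol%), catecholborane (2.5 equiv), toluene, −78 °C
Reagents that add atoms: none
Why: Corey–Bakshi–Shibata reduction, in which the α-branched alkenyl arm (C7) acts as the large and C9H2 as the small substituent, so the (S)-catalyst delivers hydride to the α face and sets 8R (8β-OH) under reagent control while catecholborane at low temperature leaves both alkenes alone.

Step 9
Reactants: 12 guaia-1(10),6-diene-4β,8β-diol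
Product: 13 6β,7β-epoxyguai-1(10)-ene-4β,8β-diol (4S,5S,6S,7R,8R)
Conditions: VO(acac)2 (5 mol%), t-BuOOH (1.05 equiv), CH2Cl2, 0 °C
Reagents that add atoms: tert-butyl hydroperoxide, CC(C)(C)OO
Why: Vanadium-catalysed hydroxyl-directed epoxidation, in which the allylic 8β-alkoxide binds the metal and delivers oxygen syn to itself, the homoallylic 4β-OH reinforces the same face so that C6 and C7 receive oxygen from the β side, and the rate advantage of an allylic alcohol spares C1=C10.

Step 10
Reactants: 13 6β,7β-epoxyguai-1(10)-ene-4β,8β-diol
Product: 14 6β,7β-epoxy-4β-hydroxyguai-1(10)-en-8-one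
Conditions: Dess–Martin periodinane, NaHCO3, CH2Cl2, 0 °C to rt
Reagents that add atoms: none
Why: Dess–Martin oxidation of the only secondary alcohol under buffered conditions, which leaves the tertiary alcohol, the epoxide and the skipped C1=C10 alkene untouched.

Step 11
Reactants: 14 6β,7β-epoxy-4β-hydroxyguai-1(10)-en-8-one
Product: 15 4β,6β-dihydroxyguai-1(10)-en-8-one (H-5 α; H-7 α; isopropyl β)
Conditions: SmI2 (2.2 equiv), THF–MeOH, −78 °C
Reagents that add atoms: none
Why: Electron-transfer reduction of an α,β-epoxy ketone to the aldol, in which the ketyl expels the C7–O bond whatever the substitution at C7, C6 keeps its β oxygen, and C7 is protonated axially on the α face anti to the axial C6 oxygen, placing the isopropyl group equatorial (β), which is also the thermodynamically preferred arrangement at this epimerisable centre.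

Step 12
Reactants: 15 4β,6β-dihydroxyguai-1(10)-en-8-one
Product: 16 guai-1(10)-ene-4β,6β,8α-triol (H-5 α; H-7 α)
Conditions: Me4NBH(OAc)3, MeCN–AcOH, −30 °C
Reagents that add atoms: none
Why: Evans–Saksena reduction, in which the axial 6β-OH exchanges onto boron and delivers hydride intramolecularly to the β face of C8 to give the 1,3-anti diol with an equatorial 8α-OH.

Step 13
Reactants: 17 vanillic acid
Product: 19 4-(tert-butyldimethylsilyloxy)-3-methoxybenzoic acid, via bis-silyl derivative 18 (not isolated)
Conditions: TBSCl (2.5 equiv), imidazole, DMF, rt; then AcOH–THF–H2O, rt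
Reagents that add atoms: tert-butyldimethylsilyl chloride, CC(C)(C)[Si](C)(C)Cl
Why: Silylation of both acidic OH groups followed by selective hydrolysis of the far more labile silyl ester leaves only the phenol blocked, so it cannot compete as a nucleophile in the esterification.

Step 14
Reactants: 16 guai-1(10)-ene-4β,6β,8α-triol; 19 4-(tert-butyldimethylsilyloxy)-3-methoxybenzoic acid
Product: 20 8α-[4-(tert-butyldimethylsilyloxy)-3-methoxybenzoyloxy]guai-1(10)-ene-4β,6β-diol
Conditions: 19 (1.05 equiv), EDC·HCl, DMAP, CH2Cl2, 0 °C to rt
Reagents that add atoms: none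
Why: Steglich esterification, in which the equatorial 8α-OH next to a CH2 group is acylated in preference to the tertiary 4-OH and to the axial 6β-OH, which sits between two branched carbons and is hydrogen-bonded to 4β-OH.

Step 15
Reactants: 20 8α-[4-(tert-butyldimethylsilyloxy)-3-methoxybenzoyloxy]guai-1(10)-ene-4β,6β-diol
Product: 21 8α-vanilloyloxyguai-1(10)-ene-4β,6β-diol (4S,5S,6R,7S,8S), CNP0299353.1
Conditions: HF·pyridine, pyridine, THF, 0 °C
Reagents that add atoms: none
Why: Fluoride-driven cleavage of the aryl silyl ether, the most labile group present, which leaves the ester, the three C–O stereocentres and the alkene untouched.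

Compound list
1 | 4-bromo-3-methylanisole | COc1ccc(Br)c(C)c1 | starting material
2 | but-3-en-2-ol (racemic) | CC(O)C=C | starting material
3 | 4-(4-methoxy-2-methylphenyl)butan-2-one | COc1ccc(CCC(C)=O)c(C)c1 | intermediate
4 | 4-(3,3-dimethoxybutyl)-3-methylanisole | COc1ccc(CCC(C)(OC)OC)c(C)c1 | intermediate
5 | 4-(3,3-dimethoxybutyl)-1-methoxy-5-methylcyclohexa-1,4-diene | COC1=CCC(CCC(C)(OC)OC)=C(C)C1 | intermediate
6 | 7,7-dibromo-4-(3,3-dimethoxybutyl)-1-methoxy-3-methylbicyclo[4.1.0]hept-3-ene (racemic, not isolated) | COC12CC(C)=C(CCC(C)(OC)OC)CC1C2(Br)Br | intermediate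
7 | 2-bromo-5-(3,3-dimethoxybutyl)-6-methylcyclohepta-2,5-dien-1-one dimethyl ketal | COC1(OC)CC(C)=C(CCC(C)(OC)OC)CC=C1Br | intermediate
8 | 5-(3,3-dimethoxybutyl)-2-isopropyl-6-methylcyclohepta-2,5-dien-1-one dimethyl ketal | COC1(OC)CC(C)=C(CCC(C)(OC)OC)CC=C1C(C)C | intermediate
9 | 2-isopropyl-6-methyl-5-(3-oxobutyl)cyclohepta-2,5-dien-1-one | CC(=O)CCC1=C(C)CC(=O)C(C(C)C)=CC1 | intermediate
10 | trienamine of 9 with 9-amino(9-deoxy)-epi-quinidine or 9-amino(9-deoxy)-epi-quinine: 1-(cinchonan-9-ylamino)-2-isopropyl-6-methyl-5-(3-oxobutyl)cyclohepta-1,3,5-triene (not isolated; hand of the amine not drawn) | CC(=O)CCC1=C(C)CC(NC(c2ccnc3ccc(OC)cc23)C2CC3CCN2CC3C=C)=C(C(C)C)C=C1 | intermediate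
11 | (4S,5R)-4β-hydroxyguaia-1(10),6-dien-8-one | O=C1CC(C)=C2CC[C@](C)(O)[C@@H]2C=C1C(C)C | intermediate
12 | guaia-1(10),6-diene-4β,8β-diol | O[C@@H]1CC(C)=C2CC[C@](C)(O)[C@@H]2C=C1C(C)C | intermediate
13 | 6β,7β-epoxyguai-1(10)-ene-4β,8β-diol | O[C@@H]1CC(C)=C2CC[C@](C)(O)[C@@H]2[C@@H]3O[C@]13C(C)C | intermediate
14 | 6β,7β-epoxy-4β-hydroxyguai-1(10)-en-8-one | O=C1CC(C)=C2CC[C@](C)(O)[C@@H]2[C@@H]3O[C@]13C(C)C | intermediate
15 | 4β,6β-dihydroxyguai-1(10)-en-8-one (7α-H) | O=C1CC(C)=C2CC[C@](C)(O)[C@@H]2[C@H](O)[C@@H]1C(C)C | intermediate
16 | guai-1(10)-ene-4β,6β,8α-triol | O[C@H]1CC(C)=C2CC[C@](C)(O)[C@@H]2[C@H](O)[C@@H]1C(C)C | intermediate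
17 | vanillic acid | COc1cc(C(=O)O)ccc1O | starting material
18 | tert-butyldimethylsilyl 4-(tert-butyldimethylsilyloxy)-3-methoxybenzoate (not isolated) | COc1cc(C(=O)O[Si](C)(C)C(C)(C)C)ccc1O[Si](C)(C)C(C)(C)C | intermediate
19 | 4-(tert-butyldimethylsilyloxy)-3-methoxybenzoic acid | COc1cc(C(=O)O)ccc1O[Si](C)(C)C(C)(C)C | intermediate
20 | 8α-[4-(tert-butyldimethylsilyloxy)-3-methoxybenzoyloxy]guai-1(10)-ene-4β,6β-diol | COc1cc(C(=O)O[C@H]2CC(C)=C3CC[C@](C)(O)[C@@H]3[C@H](O)[C@@H]2C(C)C)ccc1O[Si](C)(C)C(C)(C)C | intermediate
21 | 8α-vanilloyloxyguai-1(10)-ene-4β,6β-diol, CNP0299353.1 | COc1cc(C(=O)O[C@H]2CC(C)=C3CC[C@](C)(O)[C@@H]3[C@H](O)[C@@H]2C(C)C)ccc1O | target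

Total step count: 15. Longest linear sequence: 14 (steps 1–12, 14, 15).

Steps most likely to fail

1. Step 7.
What may go wrong:
- slow condensation of the amine with the α-branched ketone;
- drift of the dienone into its conjugated isomers;
- reversal of the aldol addition or loss of water toward the extended trienone;
- poor facial selection at C5.

The fallback uses base-mediated aldol chemistry and a reagent-controlled resolution. It sets out from 9 and returns at 12.
- Catalytic KOt-Bu in t-BuOH–THF at 0 °C generates the extended enolate under equilibrating conditions. For the same geometric reasons as in step 7, this enolate can only cyclise through C5 (intramolecular vinylogous aldol addition).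
- This should give racemic material, that is 11 together with its enantiomer (4R,5S)-4-hydroxyguaia-1(10),6-dien-8-one F1.
- The racemate is submitted to the Corey–Bakshi–Shibata reduction of step 8. Reagent control installs 8R in both enantiomers, so they become diastereomers, 12 and (4R,5S,8R)-guaia-1(10),6-diene-4,8-diol F2.
- The two diols are separated by chromatography, and 12 continues in step 9.

2. Step 4.
What may go wrong:
- competing carbene addition to the tetrasubstituted C1=C10 alkene, or double addition;
- demethylation of the oxocarbenium ion by bromide, followed by loss of HBr toward a tropone.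

The fallback abandons carbene chemistry, cleaves the enol ether and rebuilds the ring with the isopropyl carbon already in place. It sets out from 5 and returns at 9, replacing steps 4–6.
- Catalytic OsO4 with N-methylmorpholine N-oxide in aqueous acetone dihydroxylates only the enol ether, since fully substituted alkenes are very slow in this reaction. After collapse of the hemiketal this gives 4-(3,3-dimethoxybutyl)-6-hydroxy-3-methylcyclohex-3-en-1-one F3.
- Pb(OAc)4 in methanol cleaves the acyloin to methyl (Z)-7,7-dimethoxy-3-methyl-4-(2-oxoethyl)oct-3-enoate F4, whose Z geometry is inherited from the ring.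
- Acetalisation (HC(OMe)3, PPTS, MeOH) gives methyl (Z)-4-(2,2-dimethoxyethyl)-7,7-dimethoxy-3-methyloct-3-enoate F5.
- Acylation of lithiated diethyl isobutylphosphonate with this ester gives diethyl [(6Z)-7-(2,2-dimethoxyethyl)-10,10-dimethoxy-2,6-dimethyl-4-oxoundec-6-en-3-yl]phosphonate F6.
- Oxalic acid on wet silica unmasks diethyl [(6Z)-2,6-dimethyl-4,10-dioxo-7-(2-oxoethyl)undec-6-en-3-yl]phosphonate F7.
- An intramolecular Horner–Wadsworth–Emmons reaction (LiCl, i-Pr2NEt, MeCN, high dilution), in which the aldehyde reacts in preference to the methyl ketone, closes C6=C7 and gives 9.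

3. Step 9.
What may go wrong:
- homoallylic direction of the oxidant to the electron-rich C1=C10 alkene;
- over-oxidation to a bis-epoxide.

The fallback replaces electrophilic by nucleophilic oxygen transfer. It sets out from 11 and returns at 14, skipping steps 8–10.
- Enone 11 is treated with aqueous H2O2 and a salt of a 9-amino cinchona amine (Weitz–Scheffer type epoxidation under iminium activation).
- The oxidant can then attack only the electron-poor C6=C7 bond.
- The pseudo-enantiomer of the catalyst that delivers the hydroperoxide to the β face is chosen.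
- No compound outside the list is formed.

Further compounds
F1 | step 7 | (4R,5S)-4-hydroxyguaia-1(10),6-dien-8-one (enantiomer of 11) | O=C1CC(C)=C2CC[C@@](C)(O)[C@H]2C=C1C(C)C
F2 | step 7 | (4R,5S,8R)-guaia-1(10),6-diene-4,8-diol | O[C@@H]1CC(C)=C2CC[C@@](C)(O)[C@H]2C=C1C(C)C
F3 | step 4 | 4-(3,3-dimethoxybutyl)-6-hydroxy-3-methylcyclohex-3-en-1-one (racemic) | O=C1CC(C)=C(CCC(C)(OC)OC)CC1O
F4 | step 4 | methyl (Z)-7,7-dimethoxy-3-methyl-4-(2-oxoethyl)oct-3-enoate | COC(=O)C/C(C)=C(\CC=O)CCC(C)(OC)OC
F5 | step 4 | methyl (Z)-4-(2,2-dimethoxyethyl)-7,7-dimethoxy-3-methyloct-3-enoate | COC(=O)C/C(C)=C(\CC(OC)OC)CCC(C)(OC)OC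
F6 | step 4 | diethyl [(6Z)-7-(2,2-dimethoxyethyl)-10,10-dimethoxy-2,6-dimethyl-4-oxoundec-6-en-3-yl]phosphonate (racemic) | CCOP(=O)(OCC)C(C(C)C)C(=O)C/C(C)=C(\CC(OC)OC)CCC(C)(OC)OC
F7 | step 4 | diethyl [(6Z)-2,6-dimethyl-4,10-dioxo-7-(2-oxoethyl)undec-6-en-3-yl]phosphonate (racemic) | CCOP(=O)(OCC)C(C(C)C)C(=O)C/C(C)=C(\CC=O)CCC(C)=O
F0 | step 9 | none | none
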